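**Retrosynthetic overview**
- Target 14 (2,3,4,6-tetrabromo-1H-indole) comes from C3 bromination of 2,4,6-tribromo-1H-indole 12, which comes from N-desulfonylation of N-tosyl indole 11.
- Key disconnection: N1–C2 of 11, leading back to sulfonanilide 9 with an ortho CH=CBr2 group. The pyrrole ring is the only ring formed; the benzene ring with the C4 and C6 bromines and the nitrogen site is bought.
- Feature the strategy rests on: C2 is bonded to both N1 and bromine, so it is drawn from a CBr2 carbon attached to C3 (the former aldehyde carbon). One bromine leaves in the closure and the other stays on C2.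
- 9 comes from aniline 7, from nitroarene 6, from aldehyde 4 (dibromoolefination), from nitrotoluene 1 (enamine formation, then periodate cleavage).

Key step: step 6

Assumption: 1 is taken to be a catalogue compound. The target has no stereocentre, so only constitution has to be controlled.

**Route**

Step 1
Reactants: 1 1,5-dibromo-2-methyl-3-nitrobenzene; 2 N,N-dimethylformamide dimethyl acetal
Product: 3 (E)-2-(2,4-dibromo-6-nitrophenyl)-N,N-dimethylethen-1-amine
Conditions: DMF-DMA (3 equiv), DMF, 120 °C, N2; concentrate, use crude
Reagents that add atoms: N,N-dimethylformamide dimethyl acetal, COC(OC)N(C)C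
Why: Leimgruber–Batcho-type enamine condensation, in which the methyl group (acidified by the ortho nitro group and the ring bromines) condenses with the formamide acetal to the trans enamine, while both bromines sit meta to the nitro group and are not open to nucleophilic aromatic substitution.

Step 2
Reactants: 3 (E)-2-(2,4-dibromo-6-nitrophenyl)-N,N-dimethylethen-1-amine
Product: 4 2,4-dibromo-6-nitrobenzaldehyde
Conditions: NaIO4 (3 equiv), THF/H2O 1:1, 0 °C to rt
Reagents that add atoms: sodium periodate, [Na+].[O-]I(=O)(=O)=O
Why: Oxidative cleavage of the electron-rich enamine C=C bond by periodate should release the benzaldehyde and N,N-dimethylformamide without touching the nitro group or the aryl bromides.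

Step 3
Reactants: 4 2,4-dibromo-6-nitrobenzaldehyde; 5 carbon tetrabromide
Product: 6 1,5-dibromo-2-(2,2-dibromovinyl)-3-nitrobenzene
Conditions: CBr4 (2 equiv), PPh3 (4 equiv), CH2Cl2, 0 °C to rt
Reagents that add atoms: carbon tetrabromide, BrC(Br)(Br)Br
Why: Ramirez dibromoolefination (first stage of the Corey–Fuchs sequence), in which the ylide Ph3P=CBr2 formed from CBr4 and PPh3 undergoes a Wittig reaction with the electron-poor aldehyde, a reaction well established for 2-nitrobenzaldehydes and tolerant of a second ortho substituent.

Step 4
Reactants: 6 1,5-dibromo-2-(2,2-dibromovinyl)-3-nitrobenzene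
Product: 7 3,5-dibromo-2-(2,2-dibromovinyl)aniline
Conditions: SnCl2·2H2O (5 equiv), EtOH, 75 °C; aq. NaHCO3 work-up
Reagents that add atoms: none
Why: Chemoselective nitro reduction by divalent tin, which is oxidised to tetravalent tin and should leave aryl and vinyl C–Br bonds intact where catalytic hydrogenation might not.

Step 5
Reactants: 7 3,5-dibromo-2-(2,2-dibromovinyl)aniline; 8 4-toluenesulfonyl chloride
Product: 9 N-[3,5-dibromo-2-(2,2-dibromovinyl)phenyl]-4-methylbenzenesulfonamide
Conditions: TsCl (1.3 equiv), pyridine, CH2Cl2, rt to 40 °C
Reagents that add atoms: 4-toluenesulfonyl chloride, Cc1ccc(cc1)S(Cl)(=O)=O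
Why: N-Sulfonylation of the aniline with pyridine as base and nucleophilic catalyst; the weakly nucleophilic, ortho-substituted nitrogen should stop at the monosulfonamide.

Step 6
Reactants: 9 N-[3,5-dibromo-2-(2,2-dibromovinyl)phenyl]-4-methylbenzenesulfonamide
Product: 11 2,4,6-tribromo-1-tosyl-1H-indole, via bromoalkyne sulfonanilide 10 (not isolated)
Conditions: Cs2CO3 (2.5 equiv), DMF, 80 °C
Reagents that add atoms: none
Why: This is the known base-promoted, transition-metal-free cyclisation of N-sulfonyl 2-(2,2-dibromovinyl)anilines to 2-bromoindoles: carbonate deprotonates the sulfonamide and removes the vinylic hydrogen anti to one bromine, giving bromoalkyne 10 by E2 loss of HBr. The sulfonamide anion then adds to the bromine-bearing alkyne carbon and the C3 vinyl anion is protonated, which forms the N1–C2 bond and closes the pyrrole ring in a 5-endo-dig mode with the second bromine still on C2; direct addition of nitrogen to the CBr2 carbon followed by bromide loss would converge on the same product. No stereocentre is created. The step needs reaction at the vinylic bromides only: no transition metal is present to insert into the two aryl C–Br bonds or the new C2–Br bond, the aryl bromides are not activated for nucleophilic aromatic substitution, and the ortho placement of nitrogen should let ring closure outpace intermolecular N-alkynylation. The tosyl group should stay on nitrogen because no alcohol or other nucleophile able to attack sulfur is present.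

Step 7
Reactants: 11 2,4,6-tribromo-1-tosyl-1H-indole
Product: 12 2,4,6-tribromo-1H-indole
Conditions: Cs2CO3 (3 equiv), THF/MeOH 2:1, rt; aq. NH4Cl quench on completion; use promptly, keep cold and dark
Reagents that add atoms: none
Why: Nucleophilic N-desulfonylation, in which methoxide generated by Cs2CO3 attacks the sulfonyl sulfur and expels the indolide (a good leaving group here because three bromines stabilise the anion), while the C–Br bonds are spared because the ring becomes an electron-rich anion once the sulfonyl group is gone.

Step 8
Reactants: 12 2,4,6-tribromo-1H-indole; 13 N-bromosuccinimide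
Product: 14 2,3,4,6-tetrabromo-1H-indole
Conditions: NBS (1.0 equiv), anhydrous DMF, 0 °C, dark
Reagents that add atoms: N-bromosuccinimide, O=C1CCC(=O)N1Br
Why: Electrophilic aromatic substitution with NBS at C3, the only free and by far the most nucleophilic position of the pyrrole ring, while C5 and C7 on the benzene ring are deactivated by the flanking bromines; one equivalent of NBS under anhydrous conditions guards against 3,3-dibromination.

**Compound list**

1 | 1,5-dibromo-2-methyl-3-nitrobenzene | Cc1c(Br)cc(Br)cc1[N+](=O)[O-] | starting material
2 | N,N-dimethylformamide dimethyl acetal | COC(OC)N(C)C | starting material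
3 | (E)-2-(2,4-dibromo-6-nitrophenyl)-N,N-dimethylethen-1-amine | CN(C)/C=C/c1c(Br)cc(Br)cc1[N+](=O)[O-] | intermediate
4 | 2,4-dibromo-6-nitrobenzaldehyde | O=Cc1c(Br)cc(Br)cc1[N+](=O)[O-] | intermediate
5 | carbon tetrabromide | BrC(Br)(Br)Br | starting material
6 | 1,5-dibromo-2-(2,2-dibromovinyl)-3-nitrobenzene | BrC(Br)=Cc1c(Br)cc(Br)cc1[N+](=O)[O-] | intermediate
7 | 3,5-dibromo-2-(2,2-dibromovinyl)aniline | Nc1cc(Br)cc(Br)c1C=C(Br)Br | intermediate
8 | 4-toluenesulfonyl chloride | Cc1ccc(cc1)S(Cl)(=O)=O | starting material
9 | N-[3,5-dibromo-2-(2,2-dibromovinyl)phenyl]-4-methylbenzenesulfonamide | Cc1ccc(cc1)S(=O)(=O)Nc1cc(Br)cc(Br)c1C=C(Br)Br | intermediate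
10 | N-[3,5-dibromo-2-(bromoethynyl)phenyl]-4-methylbenzenesulfonamide | Cc1ccc(cc1)S(=O)(=O)Nc1cc(Br)cc(Br)c1C#CBr | intermediate
11 | 2,4,6-tribromo-1-tosyl-1H-indole | Cc1ccc(cc1)S(=O)(=O)n1c(Br)cc2c(Br)cc(Br)cc21 | intermediate
12 | 2,4,6-tribromo-1H-indole | Brc1cc2c(Br)cc(Br)cc2[nH]1 | intermediate
13 | N-bromosuccinimide | O=C1CCC(=O)N1Br | starting material
14 | 2,3,4,6-tetrabromo-1H-indole | Brc1cc(Br)c2c(Br)c(Br)[nH]c2c1 | target

**Totals**

Total step count: 8. Longest linear sequence: 8 steps (1 to 14).

**Steps most likely to fail**

Step 6 (key ring closure). After loss of HBr, the bromoalkyne may be consumed by intermolecular N-alkynylation, by oligomerisation, or by a second dehalogenation to the terminal alkyne faster than it cyclises. The fallback sets out from 3 and comes back at 11; it places the C2 bromine by directed metalation instead of by ring closure. Enamine 3 is reduced with Fe powder in acetic acid at 80 °C; the aniline formed closes onto the enamine with loss of dimethylamine (Leimgruber–Batcho indole synthesis) and should give 4,6-dibromo-1H-indole F1. N-Sulfonylation with NaH and 8 in DMF at 0 °C should give 4,6-dibromo-1-tosyl-1H-indole F2. Sulfonyl-directed deprotonation at C2 with lithium diisopropylamide, LiN(i-Pr)2, in THF at −78 °C should give 4,6-dibromo-2-lithio-1-tosyl-1H-indole F3. The metalation time is kept short so that deprotonation at C5, between the two bromines, does not compete. Quenching with 1,2-dibromo-1,1,2,2-tetrachloroethane should then give 11.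

Step 8 (C3 bromination). The N-unprotected 2-bromoindole may be over-brominated to a 3,3-dibromo-3H-indole that hydrolyses to an oxindole, or it may decompose under traces of acid before or during the bromination. The fallback sets out from 11 and comes back at 14; it brominates while nitrogen still carries the sulfonyl group. Treating 11 with Br2 in acetic acid/CH2Cl2 at 40–50 °C should give 2,3,4,6-tetrabromo-1-tosyl-1H-indole F4. The N-sulfonyl indole cannot tautomerise to a 3H-indole and tolerates excess bromine. Cleavage of the tosyl group with Cs2CO3 in THF/MeOH should then give 14 directly.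

Step 1 (enamine formation). Condensation at a methyl group crowded between bromine and nitro may be slow, and the enamine may degrade thermally during prolonged heating. The fallback sets out from 1 and comes back at 4; it oxidises the methyl group through the benzylic bromide. Wohl–Ziegler bromination of 1 with NBS 13 and catalytic dibenzoyl peroxide in refluxing PhCF3 should give 1,5-dibromo-2-(bromomethyl)-3-nitrobenzene F5. Oxidation with N-methylmorpholine N-oxide in MeCN over 4 Å molecular sieves at room temperature should then give aldehyde 4.

**Further compounds**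

F1 | step 6 | 4,6-dibromo-1H-indole | Brc1cc(Br)c2cc[nH]c2c1
F2 | step 6 | 4,6-dibromo-1-tosyl-1H-indole | Cc1ccc(cc1)S(=O)(=O)n1ccc2c(Br)cc(Br)cc21
F3 | step 6 | 4,6-dibromo-2-lithio-1-tosyl-1H-indole | [Li]c1cc2c(Br)cc(Br)cc2n1S(=O)(=O)c1ccc(C)cc1
F4 | step 8 | 2,3,4,6-tetrabromo-1-tosyl-1H-indole | Cc1ccc(cc1)S(=O)(=O)n1c(Br)c(Br)c2c(Br)cc(Br)cc21
F5 | step 1 | 1,5-dibromo-2-(bromomethyl)-3-nitrobenzene | BrCc1c(Br)cc(Br)cc1[N+](=O)[O-]
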